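The seven-membered ring (azulene numbering) carries oxygen at C-4 and C-8 on either side of a C-5 H2–C-6(CH3)=C-7 H unit. This array is a cyclopentane-1,3-dione whose C-1–C-2 bond has taken up propyne. The key step is therefore a two-carbon ring expansion of the cis-fused hexahydropentalene-1,3-dione 13: formal insertion of propyne forms C-6=C-7 and C-4–C-5 in one operation and gives the hydroazulene enedione with all ring carbons and both oxygens in place. Dione 13 is built from 2-methylcyclopentane-1,3-dione by desymmetrising reduction, chromium-mediated ring closure and a 1,2-carbonyl shift; two reductions and two acylations complete the target.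

Key step: step 9

Remark: azulene numbering is used for the hydroazulenes and pentalene numbering for the bicyclo[3.3.0]octanes; enedione 16 is a vinylogous 1,3-diketone and is assumed to equilibrate readily with its C-5=C-6 enone tautomer.

Step 1
Reactants: 1 2-methylcyclopentane-1,3-dione; 2 N-methoxy-N-methylprop-2-enamide
Product: 3 N-methoxy-N-methyl-3-(1-methyl-2,5-dioxocyclopentyl)propanamide
Conditions: DBU (0.2 equiv), MeCN, 50 °C
Reagents that add atoms: none
Why: Michael addition of the acidic 2-substituted 1,3-dione to the acrylamide should alkylate C-2 and give an achiral, prochiral dione whose amide carbonyl is inert in the next steps.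

Step 2
Reactants: 3 N-methoxy-N-methyl-3-(1-methyl-2,5-dioxocyclopentyl)propanamide
Product: 4 N-methoxy-N-methyl-3-[(1S,2S)-2-hydroxy-1-methyl-5-oxocyclopentyl]propanamide
Conditions: (R)-2-methyl-CBS-oxazaborolidine (0.2 equiv), catecholborane (1.5 equiv), toluene/CH2Cl2, −78 to −40 °C
Reagents that add atoms: none
Why: Corey–Bakshi–Shibata reduction should desymmetrise the dione, the (R)-catalyst giving the S carbinol (quaternary carbon as the large group) and hydride attack anti to the longer side chain selecting the carbonyl that makes the quaternary carbon S, while catecholborane leaves the Weinreb amide alone.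

Step 3
Reactants: 4 N-methoxy-N-methyl-3-[(1S,2S)-2-hydroxy-1-methyl-5-oxocyclopentyl]propanamide
Product: 5 N-methoxy-N-methyl-3-[(1S,2S)-1-methyl-5-oxo-2-[(trimethylsilyl)oxy]cyclopentyl]propanamide
Conditions: TMSCl, imidazole, CH2Cl2, 0 °C
Reagents that add atoms: chlorotrimethylsilane, C[Si](C)(C)Cl
Why: Silyl ether formation masks the only O–H before the enolate step and touches no stereocentre.

Step 4
Reactants: 5 N-methoxy-N-methyl-3-[(1S,2S)-1-methyl-5-oxo-2-[(trimethylsilyl)oxy]cyclopentyl]propanamide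
Product: 6 (4S,5S)-5-[3-[methoxy(methyl)amino]-3-oxopropyl]-5-methyl-4-[(trimethylsilyl)oxy]cyclopent-1-en-1-yl trifluoromethanesulfonate
Conditions: KN(SiMe3)2 (1.1 equiv), THF, −78 °C; then PhNTf2
Reagents that add atoms: N-phenylbis(trifluoromethanesulfonimide), O=S(=O)(N(c1ccccc1)S(=O)(=O)C(F)(F)F)C(F)(F)F
Why: Enol triflate formation is regiodefined because the ketone has only one enolisable α-carbon (the other is quaternary), and the ketone is deprotonated faster than the amide.

Step 5
Reactants: 6 (4S,5S)-5-[3-[methoxy(methyl)amino]-3-oxopropyl]-5-methyl-4-[(trimethylsilyl)oxy]cyclopent-1-en-1-yl trifluoromethanesulfonate; 7 isopropylmagnesium chloride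
Product: 8 (4S,5S)-5-methyl-5-(4-methyl-3-oxopentyl)-4-[(trimethylsilyl)oxy]cyclopent-1-en-1-yl trifluoromethanesulfonate
Conditions: iPrMgCl (1.5 equiv), THF, −20 to 0 °C; aq NH4Cl
Reagents that add atoms: none
Why: Weinreb ketone synthesis, in which the chelated tetrahedral adduct prevents over-addition and the enol triflate and silyl ether should be inert to the Grignard reagent at this temperature.

Step 6
Reactants: 8 (4S,5S)-5-methyl-5-(4-methyl-3-oxopentyl)-4-[(trimethylsilyl)oxy]cyclopent-1-en-1-yl trifluoromethanesulfonate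
Product: 9 (1S,3aR,4S)-3a-methyl-1-(propan-2-yl)-4-[(trimethylsilyl)oxy]-1,2,3,3a,4,5-hexahydropentalen-1-ol
Conditions: CrCl2 (6 equiv), NiCl2 (0.1 equiv), DMF, rt to 50 °C
Reagents that add atoms: none
Why: Intramolecular Nozaki–Hiyama–Kishi reaction, in which the alkenylchromium from the triflate adds 5-exo-trig to the isopropyl ketone and the isopropyl group should take the pseudo-equatorial site away from the angular methyl group, so that the new tertiary hydroxyl is cis to that methyl (1S).

Step 7
Reactants: 9 (1S,3aR,4S)-3a-methyl-1-(propan-2-yl)-4-[(trimethylsilyl)oxy]-1,2,3,3a,4,5-hexahydropentalen-1-ol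
Product: 12 (1S,3aR,4S,6S,6aS)-3a-methyl-1-(propan-2-yl)octahydropentalene-1,4,6-triol, via alkylborane 10 (not isolated), via silyl ether diol 11 (not isolated)
Conditions: BH3·THF (4 equiv), THF, 0 °C to rt; then 3 M NaOH, 30% H2O2, 0 °C to rt
Reagents that add atoms: hydrogen peroxide, OO
Why: Hydroboration–oxidation should place boron at the less substituted alkene carbon C-6 and hydrogen at C-6a from the face of the angular methyl and the borate-bound C-1 oxygen (cis ring fusion, the only unstrained mode for this bicycle), and the alkaline peroxide work-up also cleaves the trimethylsilyl ether.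

Step 8
Reactants: 12 (1S,3aR,4S,6S,6aS)-3a-methyl-1-(propan-2-yl)octahydropentalene-1,4,6-triol
Product: 13 (3aR,6S,6aR)-6-hydroxy-3a-methyl-6-(propan-2-yl)tetrahydropentalene-1,3(2H,3aH)-dione
Conditions: Dess–Martin periodinane (3 equiv), CH2Cl2, 0 °C to rt
Reagents that add atoms: none
Why: Dess–Martin oxidation should convert both secondary alcohols into the 1,3-dione (completing the 1,2-carbonyl shift) while the tertiary alcohol cannot react, and C-6a, now α to a carbonyl, rests in or equilibrates to the cis-fused configuration.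

Step 9
Reactants: 13 (3aR,6S,6aR)-6-hydroxy-3a-methyl-6-(propan-2-yl)tetrahydropentalene-1,3(2H,3aH)-dione; 14 propyne
Product: 16 (3S,3aR,8aR)-3-hydroxy-6,8a-dimethyl-3-(propan-2-yl)-2,3,3a,8a-tetrahydroazulene-4,8(1H,5H)-dione, via cyclobutenol 15 (not isolated)
Conditions: propyne (1.2 equiv), [ReBr(CO)3(thf)]2 (5 mol %), BnNC (10 mol %), toluene, 50 °C, sealed tube
Reagents that add atoms: none
Why: Proposed new method: the rhenium enolate of the enolised dione should add through C-2 of 13 to the internal carbon of coordinated propyne (Markovnikov C–C bond, the later C-7–C-6 bond), the alkenylrhenium then adds to the C-1 carbonyl to give cyclobutenol 15, and retro-aldol cleavage of the strained C-1–C-2 bond with proton return at C-5 releases the cyclohept-6-ene-4,8-dione, so that C-6=C-7 and C-4–C-5 arise in one operation. The closest known reaction type is the ReBr(CO)3-catalysed insertion of terminal alkynes into the ketone–α-carbon bond of cyclic β-keto esters (two-carbon ring expansion), which has not been shown on a 2-unsubstituted cyclic 1,3-diketone. The four-membered ring closes 4-exo-trig, and the seven-membered ring is not closed directly but results from ring expansion by C–C cleavage. No stereocentre is created in 16 (those of 15 at C-1 and C-2 of 13 are transient and set by cis-fusion on the convex face), and the three existing stereocentres should be untouched under the neutral conditions. The step needs attack at the C-1 rather than the C-3 carbonyl, which the 3a-methyl group should secure because it shields C-3 on the convex face where C-1 has only 6a-H beside it, and it needs a single insertion, for which propyne is kept near one equivalent. The double bond is expected to settle in conjugation with C-8, any C-5=C-6 tautomer equilibrating with 16 through the shared dienol.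

Step 10
Reactants: 16 (3S,3aR,8aR)-3-hydroxy-6,8a-dimethyl-3-(propan-2-yl)-2,3,3a,8a-tetrahydroazulene-4,8(1H,5H)-dione
Product: 17 (3S,3aS,4R,8aR)-3,4-dihydroxy-6,8a-dimethyl-3-(propan-2-yl)-2,3,3a,4,5,8a-hexahydroazulen-8(1H)-one
Conditions: Me4NBH(OAc)3 (5 equiv), MeCN/AcOH (1:1), −30 °C
Reagents that add atoms: none
Why: Hydroxyl-directed (Evans–Saksena) reduction, in which the C-3 alkoxyborohydride should deliver hydride intramolecularly to the saturated C-4 carbonyl from the face of 3a-H to give the 4R alcohol anti to the C-3 oxygen, while the conjugated C-8 ketone has no directing hydroxyl and any C-5=C-6 tautomer should be drained through 16 because its conjugated C-4 carbonyl reacts more slowly.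

Step 11
Reactants: 17 (3S,3aS,4R,8aR)-3,4-dihydroxy-6,8a-dimethyl-3-(propan-2-yl)-2,3,3a,4,5,8a-hexahydroazulen-8(1H)-one; 18 4-(acetyloxy)benzoyl chloride
Product: 19 (3S,3aS,4R,8aR)-3-hydroxy-6,8a-dimethyl-8-oxo-3-(propan-2-yl)-1,2,3,3a,4,5,8,8a-octahydroazulen-4-yl 4-(acetyloxy)benzoate
Conditions: Et3N (2 equiv), DMAP (0.1 equiv), CH2Cl2, 0 °C to rt
Reagents that add atoms: none
Why: DMAP-catalysed acylation with the acid chloride should esterify the only secondary hydroxyl with retention, the tertiary C-3 hydroxyl being too hindered, and the phenol is carried as its acetate.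

Step 12
Reactants: 19 (3S,3aS,4R,8aR)-3-hydroxy-6,8a-dimethyl-8-oxo-3-(propan-2-yl)-1,2,3,3a,4,5,8,8a-octahydroazulen-4-yl 4-(acetyloxy)benzoate
Product: 20 (3S,3aS,4R,8R,8aR)-3,8-dihydroxy-6,8a-dimethyl-3-(propan-2-yl)-1,2,3,3a,4,5,8,8a-octahydroazulen-4-yl 4-(acetyloxy)benzoate
Conditions: (S)-2-methyl-CBS-oxazaborolidine (0.5 equiv), catecholborane (2.5 equiv), toluene, −78 to −40 °C
Reagents that add atoms: none
Why: Corey–Bakshi–Shibata reduction under reagent control, in which the (S)-catalyst with the quaternary C-8a side as the large group should give the 8R allylic alcohol (hydroxyl cis to the angular methyl) by 1,2-addition to the s-trans-locked enone, the esters being inert to catecholborane.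

Step 13
Reactants: 20 (3S,3aS,4R,8R,8aR)-3,8-dihydroxy-6,8a-dimethyl-3-(propan-2-yl)-1,2,3,3a,4,5,8,8a-octahydroazulen-4-yl 4-(acetyloxy)benzoate; 21 3-methylbutanoyl chloride
Product: 22 (3S,3aS,4R,8R,8aR)-3-hydroxy-6,8a-dimethyl-8-[(3-methylbutanoyl)oxy]-3-(propan-2-yl)-1,2,3,3a,4,5,8,8a-octahydroazulen-4-yl 4-(acetyloxy)benzoate
Conditions: pyridine (3 equiv), DMAP (0.2 equiv), CH2Cl2, 0 °C to rt
Reagents that add atoms: none
Why: Acyl transfer to the allylic secondary hydroxyl (esterification with an acid chloride) proceeds with retention at C-8 and should again leave the tertiary hydroxyl free.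

Step 14
Reactants: 22 (3S,3aS,4R,8R,8aR)-3-hydroxy-6,8a-dimethyl-8-[(3-methylbutanoyl)oxy]-3-(propan-2-yl)-1,2,3,3a,4,5,8,8a-octahydroazulen-4-yl 4-(acetyloxy)benzoate
Product: 23 (3S,3aS,4R,8R,8aR)-3-hydroxy-6,8a-dimethyl-8-[(3-methylbutanoyl)oxy]-3-(propan-2-yl)-1,2,3,3a,4,5,8,8a-octahydroazulen-4-yl 4-hydroxybenzoate
Conditions: pyrrolidine (2 equiv), CH2Cl2, 0 °C
Reagents that add atoms: none
Why: Chemoselective aminolysis of the aryl acetate, whose phenoxide is by far the best leaving group, should free the phenol while the secondary alkyl benzoate and the allylic isovalerate remain.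

Compound list

1 | 2-methylcyclopentane-1,3-dione | CC1C(=O)CCC1=O | starting material
2 | N-methoxy-N-methylprop-2-enamide | C=CC(=O)N(C)OC | starting material
3 | N-methoxy-N-methyl-3-(1-methyl-2,5-dioxocyclopentyl)propanamide | CON(C)C(=O)CCC1(C)C(=O)CCC1=O | intermediate
4 | N-methoxy-N-methyl-3-[(1S,2S)-2-hydroxy-1-methyl-5-oxocyclopentyl]propanamide (hydroxyl cis to the side chain) | O=C1CC[C@H](O)[C@]1(C)CCC(=O)N(C)OC | intermediate
5 | N-methoxy-N-methyl-3-[(1S,2S)-1-methyl-5-oxo-2-[(trimethylsilyl)oxy]cyclopentyl]propanamide | O=C1CC[C@H](O[Si](C)(C)C)[C@]1(C)CCC(=O)N(C)OC | intermediate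
6 | (4S,5S)-5-[3-[methoxy(methyl)amino]-3-oxopropyl]-5-methyl-4-[(trimethylsilyl)oxy]cyclopent-1-en-1-yl trifluoromethanesulfonate | O=S(=O)(OC1=CC[C@H](O[Si](C)(C)C)[C@]1(C)CCC(=O)N(C)OC)C(F)(F)F | intermediate
7 | isopropylmagnesium chloride | CC(C)[Mg]Cl | starting material
8 | (4S,5S)-5-methyl-5-(4-methyl-3-oxopentyl)-4-[(trimethylsilyl)oxy]cyclopent-1-en-1-yl trifluoromethanesulfonate | O=S(=O)(OC1=CC[C@H](O[Si](C)(C)C)[C@]1(C)CCC(=O)C(C)C)C(F)(F)F | intermediate
9 | (1S,3aR,4S)-3a-methyl-1-(propan-2-yl)-4-[(trimethylsilyl)oxy]-1,2,3,3a,4,5-hexahydropentalen-1-ol (C-6=C-6a alkene, 1-OH cis to 3a-methyl) | C1[C@H](O[Si](C)(C)C)[C@]2(C)CC[C@](O)(C(C)C)C2=C1 | intermediate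
10 | C-6 alkylborane of 9, drawn as the monoalkylborane (boron and 6a-H cis to the 3a-methyl group; not isolated) | [BH2][C@H]1C[C@H](O[Si](C)(C)C)[C@]2(C)CC[C@](O)(C(C)C)[C@@H]21 | intermediate
11 | (1S,3aR,4S,6S,6aS)-3a-methyl-1-(propan-2-yl)-4-[(trimethylsilyl)oxy]octahydropentalene-1,6-diol (not isolated) | O[C@H]1C[C@H](O[Si](C)(C)C)[C@]2(C)CC[C@](O)(C(C)C)[C@@H]21 | intermediate
12 | (1S,3aR,4S,6S,6aS)-3a-methyl-1-(propan-2-yl)octahydropentalene-1,4,6-triol | O[C@H]1C[C@H](O)[C@]2(C)CC[C@](O)(C(C)C)[C@@H]21 | intermediate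
13 | (3aR,6S,6aR)-6-hydroxy-3a-methyl-6-(propan-2-yl)tetrahydropentalene-1,3(2H,3aH)-dione (cis-fused; 3a-methyl, 6a-H and 6-OH on one face) | O=C1CC(=O)[C@]2(C)CC[C@](O)(C(C)C)[C@@H]21 | intermediate
14 | propyne | CC#C | starting material
15 | cyclobutenol from 13 and propyne (cyclobutene cis-fused across C-1–C-2 of 13 on the face of 6a-H; rhenium alkoxide in the flask; not isolated) | CC1=C[C@@]2(O)[C@@H]1C(=O)[C@]3(C)CC[C@](O)(C(C)C)[C@H]23 | intermediate
16 | (3S,3aR,8aR)-3-hydroxy-6,8a-dimethyl-3-(propan-2-yl)-2,3,3a,8a-tetrahydroazulene-4,8(1H,5H)-dione | CC1=CC(=O)[C@]2(C)CC[C@](O)(C(C)C)[C@@H]2C(=O)C1 | intermediate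
17 | (3S,3aS,4R,8aR)-3,4-dihydroxy-6,8a-dimethyl-3-(propan-2-yl)-2,3,3a,4,5,8a-hexahydroazulen-8(1H)-one (4-OH trans to 3a-H) | CC1=CC(=O)[C@]2(C)CC[C@](O)(C(C)C)[C@@H]2[C@H](O)C1 | intermediate
18 | 4-(acetyloxy)benzoyl chloride | CC(=O)Oc1ccc(cc1)C(=O)Cl | starting material
19 | (3S,3aS,4R,8aR)-3-hydroxy-6,8a-dimethyl-8-oxo-3-(propan-2-yl)-1,2,3,3a,4,5,8,8a-octahydroazulen-4-yl 4-(acetyloxy)benzoate | CC1=CC(=O)[C@]2(C)CC[C@](O)(C(C)C)[C@@H]2[C@H](OC(=O)c2ccc(OC(C)=O)cc2)C1 | intermediate
20 | (3S,3aS,4R,8R,8aR)-3,8-dihydroxy-6,8a-dimethyl-3-(propan-2-yl)-1,2,3,3a,4,5,8,8a-octahydroazulen-4-yl 4-(acetyloxy)benzoate (8-OH cis to 8a-methyl) | CC1=C[C@@H](O)[C@]2(C)CC[C@](O)(C(C)C)[C@@H]2[C@H](OC(=O)c2ccc(OC(C)=O)cc2)C1 | intermediate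
21 | 3-methylbutanoyl chloride | CC(C)CC(=O)Cl | starting material
22 | (3S,3aS,4R,8R,8aR)-3-hydroxy-6,8a-dimethyl-8-[(3-methylbutanoyl)oxy]-3-(propan-2-yl)-1,2,3,3a,4,5,8,8a-octahydroazulen-4-yl 4-(acetyloxy)benzoate | CC1=C[C@@H](OC(=O)CC(C)C)[C@]2(C)CC[C@](O)(C(C)C)[C@@H]2[C@H](OC(=O)c2ccc(OC(C)=O)cc2)C1 | intermediate
23 | (3S,3aS,4R,8R,8aR)-3-hydroxy-6,8a-dimethyl-8-[(3-methylbutanoyl)oxy]-3-(propan-2-yl)-1,2,3,3a,4,5,8,8a-octahydroazulen-4-yl 4-hydroxybenzoate | CC1=C[C@@H](OC(=O)CC(C)C)[C@]2(C)CC[C@](O)(C(C)C)[C@@H]2[C@H](OC(=O)c2ccc(O)cc2)C1 | target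

Total step count: 14. Longest linear sequence: 14 steps (1 to 23).

Steps most likely to fail

(a) Step 9, the key step. The alkenylrhenium may fail to close onto the hindered carbonyl and stop at C-alkenylation. Insertion may occur on the C-3 side. The acidic C-5 methylene of the product may take up a second propyne. The fallback uses the de Mayo reaction, which is known chemistry, and sets out from 13. Irradiation of the enolised dione (medium-pressure Hg lamp, Vycor filter) with excess propa-1,2-diene in MeCN/CH2Cl2 at −40 °C should give, by head-to-head [2+2] photocycloaddition across C-1=C-2, the methylenecyclobutanol F1. F1 should open in the flask by retro-aldol cleavage to the 6-methylidene-4,8-dione F2. DBU (0.1 equiv) in CH2Cl2 at rt then moves the exocyclic double bond into conjugation, and the route is rejoined at 16.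

(b) Step 10. Reduction may proceed through the C-5=C-6 enone tautomer, which would place the double bond wrongly. Intramolecular hydride delivery may also be slow, because the C-3 hydroxyl and C-4 are trans on the five-membered ring. The fallback sets out from 16 and masks the alkene. Thia-Michael addition of thiophenol (PhSH, Et3N cat., CH2Cl2) collects both enone tautomers as the saturated sulfide dione F3 (C-6 epimers). Directed reduction as in step 10 gives the hydroxy ketone F4, and acylation with 18 as in step 11 gives the aroyl ester F5. Oxidation with mCPBA (1 equiv, CH2Cl2, −78 °C) gives the sulfoxide F6. Warming F6 in toluene with CaCO3 should bring syn-elimination toward the acidic C-7 hydrogen, and the route is rejoined at 19.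

(c) Step 6. The alkenylchromium may be protonated before it adds, or may not add to the hindered isopropyl ketone. The fallback sets out from 6 and closes the ring by acylation, then adds the isopropyl group to a ring ketone. Nickel-catalysed triflate–iodide exchange (NaI, Ni(OAc)2 10 mol %, 1,5-cyclooctadiene, Zn 20 mol %, DMA/THF) gives the alkenyl iodide F7. Iodine–lithium exchange (tBuLi 2.1 equiv, THF, −100 °C) and Parham-type cyclisation onto the Weinreb amide give the bicyclic enone F8. The organocerium reagent from 7 and CeCl3 (THF, −78 °C) should add 1,2 to the ketone anti to the angular methyl, and the route is rejoined at 9.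

Further compounds

F1 | step 9 | methylenecyclobutanol photoadduct of 13 and propa-1,2-diene (not isolated) | C=C1C[C@@]2(O)[C@@H]1C(=O)[C@]3(C)CC[C@](O)(C(C)C)[C@H]23
F2 | step 9 | (3S,3aR,8aR)-3-hydroxy-8a-methyl-6-methylidene-3-(propan-2-yl)hexahydroazulene-4,8(1H,5H)-dione | C=C1CC(=O)[C@]2(C)CC[C@](O)(C(C)C)[C@@H]2C(=O)C1
F3 | step 10 | (3S,3aR,8aR)-3-hydroxy-6,8a-dimethyl-6-(phenylsulfanyl)-3-(propan-2-yl)hexahydroazulene-4,8(1H,5H)-dione (C-6 epimers) | CC1(Sc2ccccc2)CC(=O)[C@]2(C)CC[C@](O)(C(C)C)[C@@H]2C(=O)C1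
F4 | step 10 | (3S,3aS,4R,8aR)-3,4-dihydroxy-6,8a-dimethyl-6-(phenylsulfanyl)-3-(propan-2-yl)octahydroazulen-8(1H)-one (C-6 epimers) | CC1(Sc2ccccc2)CC(=O)[C@]2(C)CC[C@](O)(C(C)C)[C@@H]2[C@H](O)C1
F5 | step 10 | (3S,3aS,4R,8aR)-3-hydroxy-6,8a-dimethyl-8-oxo-6-(phenylsulfanyl)-3-(propan-2-yl)decahydroazulen-4-yl 4-(acetyloxy)benzoate (C-6 epimers) | CC1(Sc2ccccc2)CC(=O)[C@]2(C)CC[C@](O)(C(C)C)[C@@H]2[C@H](OC(=O)c2ccc(OC(C)=O)cc2)C1
F6 | step 10 | sulfoxide of F5 (6-benzenesulfinyl; not isolated) | CC1(S(=O)c2ccccc2)CC(=O)[C@]2(C)CC[C@](O)(C(C)C)[C@@H]2[C@H](OC(=O)c2ccc(OC(C)=O)cc2)C1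
F7 | step 6 | 3-[(1S,2S)-5-iodo-1-methyl-2-[(trimethylsilyl)oxy]cyclopent-4-en-1-yl]-N-methoxy-N-methylpropanamide | IC1=CC[C@H](O[Si](C)(C)C)[C@]1(C)CCC(=O)N(C)OC
F8 | step 6 | (3aR,4S)-3a-methyl-4-[(trimethylsilyl)oxy]-3,3a,4,5-tetrahydropentalen-1(2H)-one | C1[C@H](O[Si](C)(C)C)[C@]2(C)CCC(=O)C2=C1
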